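**Plan**

- Retrosynthesis: the four MOM ethers and the C3''=C4'' double bond are removed first, leaving a ring D chroman.
- Ring D is cut at O4'–C2'' and C4''–C3'' into an ortho-quinone methide of ring B (O4'=C4'–C5'=C4'') and isobutene; C5'–C4'' is cut back to formaldehyde and the free 4'-phenol.
- Ring C is cut at O1–C2 and C3–OH (oxidative chalcone cyclisation) and at the chalcone Cα=Cβ bond (aldol), giving a ring A acetophenone and a ring B aldehyde; the C8–C(CH3)2 bond is cut back to an aryl prenyl ether (Claisen).
- Forward: the Claisen rearrangement places the 1,1-dimethylallyl group on ring A, the aldol joins rings A and B, ring C closes oxidatively, ring D closes by the hetero-Diels–Alder reaction, then dehydrogenation and deprotection follow.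
- Stereochemistry: the target has no stereocentre; the E-chalcone geometry and two racemic, transient intermediates are erased on the way.

Key step: step 11

Remark: flavonoid numbering is used (ring D atoms doubly primed); racemic transient intermediates are written without descriptors or as one enantiomer.

**Step 1**
Reactants: 1 2,4,6-trihydroxyacetophenone; 2 1-bromo-3-methylbut-2-ene (prenyl bromide)
Product: 3 1-[2,6-dihydroxy-4-(3-methylbut-2-en-1-yloxy)phenyl]ethan-1-one
Conditions: 2 (1.0 equiv), K2CO3 (1.1 equiv), acetone, rt to reflux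
Reagents that add atoms: none
Why: Williamson ether synthesis; the 4-OH is the most acidic hydroxyl and the only one not hydrogen-bonded to the acetyl group, so one equivalent of prenyl bromide under weak carbonate base should alkylate it on oxygen.

**Step 2**
Reactants: 3 1-[2,6-dihydroxy-4-(3-methylbut-2-en-1-yloxy)phenyl]ethan-1-one
Product: 5 1-[2,4,6-trihydroxy-3-(2-methylbut-3-en-2-yl)phenyl]ethan-1-one, via ortho-dienone 4 (not isolated)
Conditions: N,N-diethylaniline, 190 °C, Ar, sealed tube
Reagents that add atoms: none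
Why: Aromatic Claisen rearrangement ([3,3]-sigmatropic shift with allyl inversion, which puts the quaternary carbon on the ring) followed by enolisation of dienone 4; the two ortho positions are identical by symmetry and the para position carries the acetyl group, so neither a regioisomer nor a para-Cope relay to a normal prenyl group can arise.

**Step 3**
Reactants: 5 1-[2,4,6-trihydroxy-3-(2-methylbut-3-en-2-yl)phenyl]ethan-1-one
Product: 6 1-[2-hydroxy-4,6-bis(methoxymethoxy)-3-(2-methylbut-3-en-2-yl)phenyl]ethan-1-one
Conditions: MOMCl (2.3 equiv), iPr2NEt, CH2Cl2, 0 °C to rt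
Reagents that add atoms: chloromethyl methyl ether (MOMCl), COCCl
Why: MOM etherification under amine base; the 4-OH and 6-OH should react, whereas the 2-OH wedged between the acetyl group and the quaternary carbon is chelated to the carbonyl and the most hindered, so it should stay free for the later closure of ring C.

**Step 4**
Reactants: 7 3,4-dihydroxybenzaldehyde
Product: 8 3-hydroxy-4-(prop-2-en-1-yloxy)benzaldehyde
Conditions: allyl bromide (1.05 equiv), NaHCO3, DMF, 40 °C
Reagents that add atoms: allyl bromide, C=CCBr
Why: Regioselective Williamson etherification; the 4-OH para to the formyl group is the more acidic one and is the only one deprotonated by hydrogencarbonate.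

**Step 5**
Reactants: 8 3-hydroxy-4-(prop-2-en-1-yloxy)benzaldehyde
Product: 9 3-(methoxymethoxy)-4-(prop-2-en-1-yloxy)benzaldehyde
Conditions: MOMCl, iPr2NEt, CH2Cl2, 0 °C to rt
Reagents that add atoms: chloromethyl methyl ether (MOMCl), COCCl
Why: MOM etherification of the single remaining phenol, giving a ring B aldehyde whose two oxygens carry orthogonal groups (allyl removable by palladium, MOM by acid).

**Step 6**
Reactants: 6 1-[2-hydroxy-4,6-bis(methoxymethoxy)-3-(2-methylbut-3-en-2-yl)phenyl]ethan-1-one; 9 3-(methoxymethoxy)-4-(prop-2-en-1-yloxy)benzaldehyde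
Product: 10 (E)-1-[2-hydroxy-4,6-bis(methoxymethoxy)-3-(2-methylbut-3-en-2-yl)phenyl]-3-[3-(methoxymethoxy)-4-(prop-2-en-1-yloxy)phenyl]prop-2-en-1-one
Conditions: KOH (excess), EtOH–H2O, rt
Reagents that add atoms: none
Why: Claisen–Schmidt condensation; the methyl ketone enolate adds to the non-enolisable aldehyde and E1cB dehydration gives the conjugated E-enone, all ethers and acetals being stable to base.

**Step 7**
Reactants: 10 the E-chalcone of step 6
Product: 12 3-hydroxy-5,7-bis(methoxymethoxy)-2-[3-(methoxymethoxy)-4-(prop-2-en-1-yloxy)phenyl]-8-(2-methylbut-3-en-2-yl)-4H-chromen-4-one, via trans-dihydroflavonol 11 (not isolated)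
Conditions: 30% H2O2, 2 M NaOH, MeOH–THF, 0 °C to rt
Reagents that add atoms: hydrogen peroxide, OO
Why: Algar–Flynn–Oyamada reaction; alkaline peroxide oxidises the enone nucleophilically, the 2'-phenoxide closes ring C in the 6-endo sense to dihydroflavonol 11, and 11 is oxidised on to the flavonol in the same flask, while the isolated vinyl and allyl alkenes are inert to a nucleophilic oxidant and the low temperature should hold back 5-exo closure.

**Step 8**
Reactants: 12 the 3-hydroxyflavone of step 7
Product: 13 3,5,7-tris(methoxymethoxy)-2-[3-(methoxymethoxy)-4-(prop-2-en-1-yloxy)phenyl]-8-(2-methylbut-3-en-2-yl)-4H-chromen-4-one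
Conditions: MOMCl, iPr2NEt, CH2Cl2, 0 °C to rt
Reagents that add atoms: chloromethyl methyl ether (MOMCl), COCCl
Why: MOM etherification of the only free hydroxyl, the acidic 3-OH, which protects the flavonol against base-mediated oxidation in step 10 and against DDQ in step 12.

**Step 9**
Reactants: 13 the 4'-O-allyl tetrakis(MOM) flavonol of step 8
Product: 14 2-[4-hydroxy-3-(methoxymethoxy)phenyl]-3,5,7-tris(methoxymethoxy)-8-(2-methylbut-3-en-2-yl)-4H-chromen-4-one
Conditions: Pd(PPh3)4 (5 mol %), K2CO3, MeOH–THF, 50 °C
Reagents that add atoms: none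
Why: Tsuji–Trost-type deallylation; zerovalent palladium ionises the aryl allyl ether to an allylpalladium cation and the stabilised 4'-phenoxide, methoxide takes up the allyl group, and the C-bound 1,1-dimethylallyl chain has no leaving group while MOM acetals are inert to base.

**Step 10**
Reactants: 14 the 4'-phenol of step 9; 15 formaldehyde
Product: 16 2-[4-hydroxy-3-(hydroxymethyl)-5-(methoxymethoxy)phenyl]-3,5,7-tris(methoxymethoxy)-8-(2-methylbut-3-en-2-yl)-4H-chromen-4-one
Conditions: 37% aq. CH2O (excess), NaOH (2 equiv), THF–H2O, 40 °C; then aq. NH4Cl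
Reagents that add atoms: none
Why: Lederer–Manasse hydroxymethylation; the 4'-phenoxide attacks formaldehyde through C5', its only free ortho carbon (C3' carries OMOM, the para carbon C1' carries the chromone), as in the known C5 hydroxymethylation of vanillin, and the acetals survive the basic medium.

**Step 11**
Reactants: 16 the 4'-hydroxy-5'-(hydroxymethyl) flavonol of step 10; 17 isobutene (2-methylpropene)
Product: 19 2-[8-(methoxymethoxy)-2,2-dimethyl-3,4-dihydro-2H-chromen-6-yl]-3,5,7-tris(methoxymethoxy)-8-(2-methylbut-3-en-2-yl)-4H-chromen-4-one, via ortho-quinone methide 18 (not isolated)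
Conditions: 17 (condensed, ca. 50 equiv), toluene (0.02 M in 16), steel autoclave, 180 °C
Reagents that add atoms: none
Why: On heating, the ortho-hydroxybenzyl alcohol of ring B loses water by 1,4-elimination to give ortho-quinone methide 18, whose O4'=C4'–C5'=C4'' heterodiene adds isobutene in an inverse-electron-demand hetero-Diels–Alder reaction; the closest known reaction type is the thermal chroman synthesis from salicyl alcohols (or their benzodioxaborins) and alkenes. Ring D closes as a six-membered ring by this intermolecular [4+2] cycloaddition, which forms C4''–C3'' and O4'–C2'' together and restores the aromaticity of ring B. No stereocentre arises, because C2'' carries two methyl groups and C3'' and C4'' are methylene carbons. The step needs regioselectivity (oxygen to the tertiary carbon), which should follow from the electrophilic methide carbon bonding to the unsubstituted, more nucleophilic terminus of isobutene; conjugation of ring B to the pyranone carbonyl makes 18 electron-poor and matches it to the electron-rich 1,1-disubstituted alkene. It also needs chemoselectivity over the monosubstituted C8 vinyl group and over self-addition of 18, which the large excess of isobutene and the high dilution of 16 should secure; re-addition of water to 18 is reversible, so the cycloaddition should drain the equilibrium.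

**Step 12**
Reactants: 19 the chroman of step 11
Product: 20 2-[8-(methoxymethoxy)-2,2-dimethyl-2H-chromen-6-yl]-3,5,7-tris(methoxymethoxy)-8-(2-methylbut-3-en-2-yl)-4H-chromen-4-one
Conditions: DDQ (2.5 equiv), 1,4-dioxane, reflux
Reagents that add atoms: none
Why: DDQ dehydrogenation of a 2,2-dimethylchroman to the 2H-chromene; hydride abstraction from benzylic C4'' gives a cation stabilised by the ortho ring oxygen O4', loss of a C3'' proton gives the double bond, and the quaternary C2'' stops the oxidation at the chromene.

**Step 13**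
Reactants: 20 the chromene tetrakis(MOM) ether of step 12
Product: 21 Broussonol A, 3,5,7-trihydroxy-2-(8-hydroxy-2,2-dimethyl-2H-chromen-6-yl)-8-(2-methylbut-3-en-2-yl)-4H-chromen-4-one
Conditions: 3 M HCl in MeOH, THF, 40 °C
Reagents that add atoms: none
Why: Acid-catalysed acetal solvolysis (MOM ether cleavage), in which methanol takes up the methoxymethyl cation; the conditions are mild enough that the chromene and the 1,1-dimethylallyl alkenes, which would react only through carbocations, should persist.

**Compound list**

1 | 2,4,6-trihydroxyacetophenone | CC(=O)c1c(O)cc(O)cc1O | starting material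
2 | 1-bromo-3-methylbut-2-ene (prenyl bromide) | CC(C)=CCBr | starting material
3 | 1-[2,6-dihydroxy-4-(3-methylbut-2-en-1-yloxy)phenyl]ethan-1-one | CC(=O)c1c(O)cc(OCC=C(C)C)cc1O | intermediate
4 | 4-acetyl-3,5-dihydroxy-6-(2-methylbut-3-en-2-yl)cyclohexa-2,4-dien-1-one (racemic ortho-dienone, not isolated) | CC(=O)C1=C(O)C(C(C)(C)C=C)C(=O)C=C1O | intermediate
5 | 1-[2,4,6-trihydroxy-3-(2-methylbut-3-en-2-yl)phenyl]ethan-1-one | CC(=O)c1c(O)cc(O)c(C(C)(C)C=C)c1O | intermediate
6 | 1-[2-hydroxy-4,6-bis(methoxymethoxy)-3-(2-methylbut-3-en-2-yl)phenyl]ethan-1-one | CC(=O)c1c(OCOC)cc(OCOC)c(C(C)(C)C=C)c1O | intermediate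
7 | 3,4-dihydroxybenzaldehyde | O=Cc1ccc(O)c(O)c1 | starting material
8 | 3-hydroxy-4-(prop-2-en-1-yloxy)benzaldehyde | O=Cc1ccc(OCC=C)c(O)c1 | intermediate
9 | 3-(methoxymethoxy)-4-(prop-2-en-1-yloxy)benzaldehyde | O=Cc1ccc(OCC=C)c(OCOC)c1 | intermediate
10 | (E)-1-[2-hydroxy-4,6-bis(methoxymethoxy)-3-(2-methylbut-3-en-2-yl)phenyl]-3-[3-(methoxymethoxy)-4-(prop-2-en-1-yloxy)phenyl]prop-2-en-1-one | C=CC(C)(C)c1c(O)c(C(=O)/C=C/c2ccc(OCC=C)c(OCOC)c2)c(OCOC)cc1OCOC | intermediate
11 | rac-(2R,3R)-3-hydroxy-5,7-bis(methoxymethoxy)-2-[3-(methoxymethoxy)-4-(prop-2-en-1-yloxy)phenyl]-8-(2-methylbut-3-en-2-yl)chroman-4-one (trans, one enantiomer drawn, not isolated) | C=CC(C)(C)c1c(OCOC)cc(OCOC)c2c1O[C@H](c1ccc(OCC=C)c(OCOC)c1)[C@@H](O)C2=O | intermediate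
12 | 3-hydroxy-5,7-bis(methoxymethoxy)-2-[3-(methoxymethoxy)-4-(prop-2-en-1-yloxy)phenyl]-8-(2-methylbut-3-en-2-yl)-4H-chromen-4-one | C=CC(C)(C)c1c(OCOC)cc(OCOC)c2c(=O)c(O)c(-c3ccc(OCC=C)c(OCOC)c3)oc12 | intermediate
13 | 3,5,7-tris(methoxymethoxy)-2-[3-(methoxymethoxy)-4-(prop-2-en-1-yloxy)phenyl]-8-(2-methylbut-3-en-2-yl)-4H-chromen-4-one | C=CC(C)(C)c1c(OCOC)cc(OCOC)c2c(=O)c(OCOC)c(-c3ccc(OCC=C)c(OCOC)c3)oc12 | intermediate
14 | 2-[4-hydroxy-3-(methoxymethoxy)phenyl]-3,5,7-tris(methoxymethoxy)-8-(2-methylbut-3-en-2-yl)-4H-chromen-4-one | C=CC(C)(C)c1c(OCOC)cc(OCOC)c2c(=O)c(OCOC)c(-c3ccc(O)c(OCOC)c3)oc12 | intermediate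
15 | formaldehyde | C=O | starting material
16 | 2-[4-hydroxy-3-(hydroxymethyl)-5-(methoxymethoxy)phenyl]-3,5,7-tris(methoxymethoxy)-8-(2-methylbut-3-en-2-yl)-4H-chromen-4-one | C=CC(C)(C)c1c(OCOC)cc(OCOC)c2c(=O)c(OCOC)c(-c3cc(OCOC)c(O)c(CO)c3)oc12 | intermediate
17 | isobutene (2-methylpropene) | CC(C)=C | starting material
18 | 2-[5-(methoxymethoxy)-3-methylidene-4-oxocyclohexa-1,5-dien-1-yl]-3,5,7-tris(methoxymethoxy)-8-(2-methylbut-3-en-2-yl)-4H-chromen-4-one (ortho-quinone methide, not isolated) | C=CC(C)(C)c1c(OCOC)cc(OCOC)c2c(=O)c(OCOC)c(C3=CC(=C)C(=O)C(OCOC)=C3)oc12 | intermediate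
19 | 2-[8-(methoxymethoxy)-2,2-dimethyl-3,4-dihydro-2H-chromen-6-yl]-3,5,7-tris(methoxymethoxy)-8-(2-methylbut-3-en-2-yl)-4H-chromen-4-one | C=CC(C)(C)c1c(OCOC)cc(OCOC)c2c(=O)c(OCOC)c(-c3cc(OCOC)c4c(c3)CCC(C)(C)O4)oc12 | intermediate
20 | 2-[8-(methoxymethoxy)-2,2-dimethyl-2H-chromen-6-yl]-3,5,7-tris(methoxymethoxy)-8-(2-methylbut-3-en-2-yl)-4H-chromen-4-one | C=CC(C)(C)c1c(OCOC)cc(OCOC)c2c(=O)c(OCOC)c(-c3cc(OCOC)c4c(c3)C=CC(C)(C)O4)oc12 | intermediate
21 | Broussonol A | C=CC(C)(C)c1c(O)cc(O)c2c(=O)c(O)c(-c3cc(O)c4c(c3)C=CC(C)(C)O4)oc12 | target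

**Step count and risks**

Total step count: 13. Longest linear sequence: 11 steps (steps 1 to 3, then 6 to 13); the ring B aldehyde branch takes 2 steps (4 and 5).

Steps most likely to fail:

Step 11. The quinone methide may oligomerise, or acetals may be lost at 180 °C, before isobutene is captured. The fallback leaves the cycloaddition and builds the chromene by a sigmatropic route. It sets out from phenol 14: O-alkylation with 3-chloro-3-methylbut-1-yne (K2CO3, KI, acetone, reflux) should give the 4'-O-(2-methylbut-3-yn-2-yl) ether F1. Heating F1 in N,N-diethylaniline at about 150 °C should bring about propargyl Claisen rearrangement to C5' (the only free ortho carbon), a 1,5-hydrogen shift and oxa-6π electrocyclisation. This comes back to the route at chromene 20, so compounds 16 and 19 and step 12 are bypassed.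

Step 7. The chalcone carries a substituent at C6' of the ketone ring, which may divert the oxidative cyclisation towards 5-exo closure (aurone formation). The fallback sets out from chalcone 10 and separates ring closure from oxygenation. Oxa-Michael cyclisation (NaOAc, EtOH, reflux) should give the racemic flavanone F2. Dehydrogenation with DDQ in 1,4-dioxane at reflux should give the flavone F3. Lithiation of F3 at C3 (LiN(iPr)2, THF, −78 °C), borylation with B(OMe)3 and oxidative work-up (H2O2, AcOH) should then install the 3-hydroxyl. This comes back to the route at flavonol 12.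

Step 10. Electrophilic substitution on the phenoxide, which is deactivated by conjugation to the chromone, may be sluggish, and the product may condense with unreacted phenol to diarylmethanes on prolonged reaction. The fallback sets out from phenol 14 and uses boron-templated, ortho-specific delivery of formaldehyde. Treatment with PhB(OH)2, paraformaldehyde and catalytic EtCO2H in toluene at reflux with water separation should give the 2-phenyl-4H-1,3,2-benzodioxaborin F4. Transesterification with propane-1,3-diol in THF at rt should release the ortho-hydroxybenzyl alcohol. This comes back to the route at compound 16.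

**Further compounds**

F1 | step 11 | 3,5,7-tris(methoxymethoxy)-2-[3-(methoxymethoxy)-4-(2-methylbut-3-yn-2-yloxy)phenyl]-8-(2-methylbut-3-en-2-yl)-4H-chromen-4-one | C=CC(C)(C)c1c(OCOC)cc(OCOC)c2c(=O)c(OCOC)c(-c3ccc(OC(C)(C)C#C)c(OCOC)c3)oc12
F2 | step 7 | racemic 5,7-bis(methoxymethoxy)-2-[3-(methoxymethoxy)-4-(prop-2-en-1-yloxy)phenyl]-8-(2-methylbut-3-en-2-yl)chroman-4-one | C=CC(C)(C)c1c(OCOC)cc(OCOC)c2c1OC(c1ccc(OCC=C)c(OCOC)c1)CC2=O
F3 | step 7 | 5,7-bis(methoxymethoxy)-2-[3-(methoxymethoxy)-4-(prop-2-en-1-yloxy)phenyl]-8-(2-methylbut-3-en-2-yl)-4H-chromen-4-one | C=CC(C)(C)c1c(OCOC)cc(OCOC)c2c(=O)cc(-c3ccc(OCC=C)c(OCOC)c3)oc12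
F4 | step 10 | 3,5,7-tris(methoxymethoxy)-2-[8-(methoxymethoxy)-2-phenyl-4H-1,3,2-benzodioxaborin-6-yl]-8-(2-methylbut-3-en-2-yl)-4H-chromen-4-one | C=CC(C)(C)c1c(OCOC)cc(OCOC)c2c(=O)c(OCOC)c(-c3cc(OCOC)c4OB(c5ccccc5)OCc4c3)oc12
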